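**Plan**
- Retrosynthesis cuts the two ring A bonds C4a–C5 and C8–C8a. This gives fragment 1, a sulfinyl dihydropyranone holding O1, C2, C3, C4, C4a and C8a, and fragment 2, a silylated β-ketoester diene holding C5–C8 with the prenyl group and the whole C1' side chain.
- Enabling feature: ring A alternates oxygen-bearing C5, C7 and C8a with carbon-bearing C4a, C6 and C8. That is the pattern a 1,1,3-trioxygenated diene (C5 to C8) leaves when it adds across the C4a=C8a bond of a pyranone carrying a leaving group on C4a.
- Forward order: ring B first (aldol, β-ketosulfoxide, aminomethylenation and ring closure), then the chain (anhydride opening, two-carbon homologation, prenylation, silylation), then ring A by [4+2] addition and aromatization, which should deliver the target directly.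
- Stereochemistry: C2 and C3 come from an Evans syn aldol, C1' from an enantioselective methanolysis of a prochiral anhydride. The key step creates no lasting stereocentre and leaves these three untouched.

Key step: step 11

Assumption: (DHQ)2AQN is taken to open anhydride 12 to the (R)-half-ester 13, by analogy with other 3-alkylglutaric anhydrides; if the sense of induction proved opposite, the pseudoenantiomeric (DHQD)2AQN would be used in the same way.
Remark: sulfoxide 6 is used as the racemate, so 8, 9 and 10 are mixtures of sulfur epimers; this is harmless because sulfur is lost in step 11.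

**Step 1**
Reactants: 1 (S)-4-benzyl-3-propanoyl-1,3-oxazolidin-2-one; 2 acetaldehyde
Product: 4 (S)-4-benzyl-3-[(2S,3R)-3-hydroxy-2-methylbutanoyl]-1,3-oxazolidin-2-one, via dibutylboron (Z)-enolate 3 (not isolated)
Conditions: Bu2BOTf, i-Pr2NEt, CH2Cl2, 0 °C; 2, −78 → 0 °C; pH 7 buffer, MeOH, 30% H2O2, 0 °C
Reagents that add atoms: none
Why: Evans syn aldol reaction, in which the (Z)-boron enolate should react through a Zimmerman–Traxler chair on the face away from the benzyl group and so set the future C3 (S) and C2 (R) of ring B in the syn relationship.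

**Step 2**
Reactants: 4 (S)-4-benzyl-3-[(2S,3R)-3-hydroxy-2-methylbutanoyl]-1,3-oxazolidin-2-one
Product: 5 (2S,3R)-3-hydroxy-N-methoxy-N,2-dimethylbutanamide
Conditions: MeNHOMe·HCl, AlMe3, CH2Cl2, −10 → 0 °C; aq. potassium sodium tartrate
Reagents that add atoms: N,O-dimethylhydroxylamine hydrochloride, CNOC.Cl
Why: Weinreb transamidation of a syn-aldol imide by the aluminium amide, assisted by the free β-hydroxyl, is the standard auxiliary release and should leave both stereocentres untouched.

**Step 3**
Reactants: 5 (2S,3R)-3-hydroxy-N-methoxy-N,2-dimethylbutanamide; 6 methyl p-tolyl sulfoxide (racemic)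
Product: 8 (3S,4R)-4-hydroxy-3-methyl-1-(p-tolylsulfinyl)pentan-2-one, via lithiated sulfoxide 7 (not isolated)
Conditions: 6 (3 equiv), LiN(i-Pr)2 (LDA, 3 equiv), THF, −78 °C; then 5, −78 → −30 °C; aq. NH4Cl
Reagents that add atoms: none
Why: Acylation of an α-sulfinyl carbanion by a Weinreb amide (β-ketosulfoxide synthesis), in which the chelated tetrahedral intermediate should prevent over-addition and keep the ketone masked until the quench, so that the adjacent C3 centre is not enolized.

**Step 4**
Reactants: 8 (3S,4R)-4-hydroxy-3-methyl-1-(p-tolylsulfinyl)pentan-2-one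
Product: 10 (2R,3S)-2,3-dimethyl-5-(p-tolylsulfinyl)-2,3-dihydro-4H-pyran-4-one, via enaminone 9 (not isolated)
Conditions: Me2NCH(OMe)2, CH2Cl2, 23 °C; then CF3CO2H, CH2Cl2, 0 → 23 °C
Reagents that add atoms: N,N-dimethylformamide dimethyl acetal, COC(OC)N(C)C
Why: Aminomethylenation of the doubly activated methylene followed by acid-promoted addition–elimination of the hydroxyl onto the enaminone (the chromone synthesis from β-ketosulfoxides, transposed to an aldol) should close ring B with no bond to C2 or C3 broken, so the syn aldol becomes the cis-dimethyl pyranone.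

**Step 5**
Reactants: 11 3-propylglutaric acid
Product: 12 3-propylglutaric anhydride (4-propyloxane-2,6-dione)
Conditions: Ac2O, reflux; distillation
Reagents that add atoms: none
Why: Dehydrative cyclization of a glutaric acid to its six-membered anhydride with acetic anhydride is routine.

**Step 6**
Reactants: 12 3-propylglutaric anhydride
Product: 13 (3R)-3-(2-methoxy-2-oxoethyl)hexanoic acid
Conditions: MeOH (10 equiv), (DHQ)2AQN (10 mol %), Et2O, −40 °C
Reagents that add atoms: methanol, CO
Why: Cinchona-alkaloid-catalysed enantioselective methanolysis (desymmetrization) of a prochiral 3-substituted glutaric anhydride, in which general-base activation of methanol inside the chiral pocket should distinguish the enantiotopic carbonyls and set C1'.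

**Step 7**
Reactants: 13 (3R)-3-(2-methoxy-2-oxoethyl)hexanoic acid
Product: 15 dimethyl (5R)-3-oxo-5-propylheptanedioate, via acyl imidazolide 14 (not isolated)
Conditions: CDI, THF, 23 °C; then KO2CCH2CO2Me, MgCl2, Et3N, MeCN/THF, 23 → 45 °C; 1 M HCl
Reagents that add atoms: potassium methyl malonate, [K+].[O-]C(=O)CC(=O)OC
Why: Masamune–Brooks homologation, a decarboxylative Claisen condensation of the magnesium malonate half-ester with the acyl imidazolide, is near neutral and should spare the methyl ester and the β-stereocentre.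

**Step 8**
Reactants: 15 dimethyl (5R)-3-oxo-5-propylheptanedioate; 16 prenyl bromide
Product: 17 dimethyl (5R)-2-(3-methylbut-2-en-1-yl)-3-oxo-5-propylheptanedioate (both C2 epimers)
Conditions: 16 (1.05 equiv), K2CO3, acetone, 23 °C
Reagents that add atoms: none
Why: C-alkylation of a β-ketoester enolate with an allylic bromide (SN2) should give the mono-prenyl compound; the new C2 centre is irrelevant because it becomes sp2 in the next step.

**Step 9**
Reactants: 17 dimethyl (5R)-2-(3-methylbut-2-en-1-yl)-3-oxo-5-propylheptanedioate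
Product: 18 dimethyl (5R)-2-(3-methylbut-2-en-1-yl)-5-propyl-3-(trimethylsilyloxy)hept-2-enedioate (E/Z mixture)
Conditions: Me3SiCl, Et3N, toluene, 23 °C; filtration under argon
Reagents that add atoms: chlorotrimethylsilane, C[Si](C)(C)Cl
Why: O-silylation of the β-ketoester to the conjugated silyl enol ether is the first stage of the standard two-stage preparation of 1-alkoxy-1,3-bis(silyloxy)dienes.

**Step 10**
Reactants: 18 dimethyl (5R)-2-(3-methylbut-2-en-1-yl)-5-propyl-3-(trimethylsilyloxy)hept-2-enedioate
Product: 20 (3Z,5R)-1,7-dimethoxy-2-(3-methylbut-2-en-1-yl)-5-propyl-1,3,7-tris(trimethylsilyloxy)hepta-1,3,6-triene, via dilithium bis-enolate 19 (not isolated)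
Conditions: LiN(i-Pr)2 (2.3 equiv), THF, −78 °C; Me3SiCl (2.6 equiv), −78 → 0 °C; pentane, filtration, no aqueous work-up
Reagents that add atoms: chlorotrimethylsilane, C[Si](C)(C)Cl
Why: Kinetic γ-deprotonation of the β-silyloxy enoate together with deliberate α-deprotonation of the remote ester, then O-silylation (second stage of the standard diene preparation), should give the (3Z) diene; silylating the side-chain ester as well avoids a mixture, and that group reverts to the methyl ester on acidic work-up.

**Step 11**
Reactants: 10 (2R,3S)-2,3-dimethyl-5-(p-tolylsulfinyl)-2,3-dihydro-4H-pyran-4-one; 20 (3Z,5R)-1,7-dimethoxy-2-(3-methylbut-2-en-1-yl)-5-propyl-1,3,7-tris(trimethylsilyloxy)hepta-1,3,6-triene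
Product: 23 methyl (3S)-3-[(2R,3S)-5,7-dihydroxy-2,3-dimethyl-6-(3-methylbut-2-en-1-yl)-4-oxo-3,4-dihydro-2H-chromen-8-yl]hexanoate, via sulfinyl cycloadduct 21 (not isolated), via dienyl ketal 22 (not isolated)
Conditions: 20 (1.5 equiv), ZnBr2 (1.1 equiv), CH2Cl2, −40 → 23 °C; then toluene, 60 °C; then 0.5 M HCl, THF, 0 °C
Reagents that add atoms: none
Why: Proposed new method: ZnBr2 chelated between the sulfinyl and C4 oxygens should make C8a of 10 electrophilic enough for the dienol ether terminus of 20 (future C8) to bond to it while the ketene acetal carbon (future C5) bonds to the sulfinyl-bearing C4a, either as an asynchronous Diels–Alder reaction or as a Mukaiyama–Michael addition followed at once by collapse of the zwitterion, giving 21. The closest known reaction types are the cycloaddition–aromatization of 1-methoxy-1,3-bis(silyloxy)dienes with sulfinyl- or haloquinones and of silyloxydienes with 3-substituted chromones to give xanthones. Ring A is the only ring closed and arises by intermolecular [4+2] annulation onto the C4a=C8a bond; warming should bring about sulfoxide syn-elimination (sulfur and H8a are cis in 21) to 22, and dilute acid then removes the silyl groups, expels methanol from the C5 ketal and lets the ring tautomerize to the phloroglucinol. No stereocentre of the product is formed here: the centres created in 21 are all destroyed, and C2, C3 and C1' pass through unchanged because the O1–C2 bond is never broken and no base is present. The selectivity needed is regiochemical and chemoselective: pairing the nucleophilic C8 terminus with the β-alkoxy enone carbon fixes acyl, prenyl and side chain around the ring, the (Z)-enol ether permits the s-cis diene, and the isolated side-chain ketene acetal, less nucleophilic than the dienol ether terminus and outcompeted when 20 is in excess, should remain a spectator.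

**Compound list**
1 | (S)-4-benzyl-3-propanoyl-1,3-oxazolidin-2-one | CCC(=O)N1[C@@H](Cc2ccccc2)COC1=O | starting material
2 | acetaldehyde | CC=O | starting material
3 | (S)-4-benzyl-3-[(Z)-1-(dibutylboryloxy)prop-1-en-1-yl]-1,3-oxazolidin-2-one | CCCCB(CCCC)O/C(=C\C)N1[C@@H](Cc2ccccc2)COC1=O | intermediate (not isolated)
4 | (S)-4-benzyl-3-[(2S,3R)-3-hydroxy-2-methylbutanoyl]-1,3-oxazolidin-2-one | C[C@@H](O)[C@H](C)C(=O)N1[C@@H](Cc2ccccc2)COC1=O | intermediate
5 | (2S,3R)-3-hydroxy-N-methoxy-N,2-dimethylbutanamide | C[C@@H](O)[C@H](C)C(=O)N(C)OC | intermediate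
6 | methyl p-tolyl sulfoxide (racemic) | CS(=O)c1ccc(C)cc1 | starting material
7 | [(p-tolylsulfinyl)methyl]lithium | [Li]CS(=O)c1ccc(C)cc1 | intermediate (not isolated)
8 | (3S,4R)-4-hydroxy-3-methyl-1-(p-tolylsulfinyl)pentan-2-one (sulfur epimers) | C[C@@H](O)[C@H](C)C(=O)CS(=O)c1ccc(C)cc1 | intermediate
9 | (4S,5R)-1-(dimethylamino)-5-hydroxy-4-methyl-2-(p-tolylsulfinyl)hex-1-en-3-one (sulfur epimers) | C[C@@H](O)[C@H](C)C(=O)C(=CN(C)C)S(=O)c1ccc(C)cc1 | intermediate (not isolated)
10 | (2R,3S)-2,3-dimethyl-5-(p-tolylsulfinyl)-2,3-dihydro-4H-pyran-4-one (sulfur epimers) | Cc1ccc(cc1)S(=O)C1=CO[C@H](C)[C@H](C)C1=O | intermediate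
11 | 3-propylglutaric acid | CCCC(CC(=O)O)CC(=O)O | starting material
12 | 3-propylglutaric anhydride (4-propyloxane-2,6-dione) | CCCC1CC(=O)OC(=O)C1 | intermediate
13 | (3R)-3-(2-methoxy-2-oxoethyl)hexanoic acid | CCC[C@@H](CC(=O)OC)CC(=O)O | intermediate
14 | methyl (3R)-3-[2-(1H-imidazol-1-yl)-2-oxoethyl]hexanoate | CCC[C@@H](CC(=O)OC)CC(=O)n1ccnc1 | intermediate (not isolated)
15 | dimethyl (5R)-3-oxo-5-propylheptanedioate | CCC[C@@H](CC(=O)OC)CC(=O)CC(=O)OC | intermediate
16 | prenyl bromide (1-bromo-3-methylbut-2-ene) | CC(C)=CCBr | starting material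
17 | dimethyl (5R)-2-(3-methylbut-2-en-1-yl)-3-oxo-5-propylheptanedioate (C2 epimers) | CCC[C@@H](CC(=O)OC)CC(=O)C(CC=C(C)C)C(=O)OC | intermediate
18 | dimethyl (5R)-2-(3-methylbut-2-en-1-yl)-5-propyl-3-(trimethylsilyloxy)hept-2-enedioate (E/Z mixture) | CCC[C@@H](CC(=O)OC)CC(O[Si](C)(C)C)=C(CC=C(C)C)C(=O)OC | intermediate
19 | dilithium bis-enolate of 18 (remote ester enolate and 3Z dienolate, 5R) | CCC[C@@H](C=C(OC)O[Li])/C=C(O[Si](C)(C)C)/C(CC=C(C)C)=C(OC)O[Li] | intermediate (not isolated)
20 | (3Z,5R)-1,7-dimethoxy-2-(3-methylbut-2-en-1-yl)-5-propyl-1,3,7-tris(trimethylsilyloxy)hepta-1,3,6-triene | CCC[C@@H](C=C(OC)O[Si](C)(C)C)/C=C(O[Si](C)(C)C)/C(CC=C(C)C)=C(OC)O[Si](C)(C)C | intermediate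
21 | (2R,3S)-5-methoxy-8-[(3R)-1-methoxy-1-(trimethylsilyloxy)hex-1-en-3-yl]-2,3-dimethyl-6-(3-methylbut-2-en-1-yl)-4a-(p-tolylsulfinyl)-5,7-bis(trimethylsilyloxy)-2,3,4a,5,8,8a-hexahydro-4H-chromen-4-one (mixture at C4a, C5, C8, C8a and sulfur) | CCC[C@@H](C=C(OC)O[Si](C)(C)C)C1C(O[Si](C)(C)C)=C(CC=C(C)C)C(OC)(O[Si](C)(C)C)C2(S(=O)c3ccc(C)cc3)C1O[C@H](C)[C@H](C)C2=O | intermediate (not isolated)
22 | (2R,3S)-5-methoxy-8-[(3R)-1-methoxy-1-(trimethylsilyloxy)hex-1-en-3-yl]-2,3-dimethyl-6-(3-methylbut-2-en-1-yl)-5,7-bis(trimethylsilyloxy)-2,3,5,8-tetrahydro-4H-chromen-4-one (mixture at C5 and C8) | CCC[C@@H](C=C(OC)O[Si](C)(C)C)C1C(O[Si](C)(C)C)=C(CC=C(C)C)C(OC)(O[Si](C)(C)C)C2=C1O[C@H](C)[C@H](C)C2=O | intermediate (not isolated)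
23 | methyl (3S)-3-[(2R,3S)-5,7-dihydroxy-2,3-dimethyl-6-(3-methylbut-2-en-1-yl)-4-oxo-3,4-dihydro-2H-chromen-8-yl]hexanoate | CCC[C@@H](CC(=O)OC)c1c(O)c(CC=C(C)C)c(O)c2c1O[C@H](C)[C@H](C)C2=O | target

**Step count**
Total: 11 steps. Longest linear sequence: 7 steps (steps 5 to 11); the pyranone branch is 4 steps before the union.

**Steps most likely to fail**

1. Step 11. The push-pull enone may react too slowly, the Michael addition may not be followed by ring closure (silyl transfer giving an open-chain adduct), or the side-chain ketene acetal may add in competition. The fallback sets out from 10 and 20, makes the two ring A bonds one at a time by known reaction types, and comes back to the route at 23.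
   - A Lewis-acid-mediated vinylogous Mukaiyama–Michael addition (ZnBr2, CH2Cl2, −78 °C, immediate hydrolytic work-up), the reaction type by which bis-silyl dienes are added to chromones and silyl enol ethers to dihydropyranones, forms C8–C8a. It should give dimethyl (5S)-4-[(5S,6R)-5,6-dimethyl-4-oxo-3-(p-tolylsulfinyl)oxan-2-yl]-2-(3-methylbut-2-en-1-yl)-3-oxo-5-propylheptanedioate F1.
   - Sulfoxide syn-elimination in toluene at 80 °C (the conjugate addition–elimination way to 2-substituted chromones) should give dimethyl (5S)-4-[(2R,3S)-2,3-dimethyl-4-oxo-3,4-dihydro-2H-pyran-6-yl]-2-(3-methylbut-2-en-1-yl)-3-oxo-5-propylheptanedioate F2, a cyclic enol ether of a 3,5,7-triketo ester.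
   - Claisen cyclization of F2 (NaOMe, MeOH, 0 °C, short contact), the closure used in biomimetic acylphloroglucinol syntheses from triketo esters, forms C4a–C5 with loss of methanol and returns 23. The base step must be kept short and cold to protect the cis C3 centre.

2. Step 10. Double deprotonation may be incomplete at the hindered γ-methylene, the C3=C4 geometry may be lost, or the diene may hydrolyse on isolation. The fallback sets out from 17, bypasses 18 to 20 and comes back at 23.
   - Soft enolization of 17 with Me3SiOTf and Et3N (Et2O, 0 °C), the strong-base-free way from 1,3-dicarbonyl compounds to 1,3-bis(silyloxy)dienes, should leave the side-chain ester as it is, or at worst α-silylated and restored by acid. It should give methyl (3S,4Z)-7-methoxy-6-(3-methylbut-2-en-1-yl)-3-propyl-5,7-bis(trimethylsilyloxy)hepta-4,6-dienoate F3.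
   - F3 takes the place of 20 in step 11 and should give 23 under the same conditions.

3. Step 4. The β-hydroxy ketone may dehydrate or undergo retro-aldol cleavage during aminomethylenation, or C3 may epimerize before the ring closes. The fallback sets out from 5, builds the ring before sulfur is introduced, and comes back at 10.
   - Addition of HC≡CMgBr (THF, 0 °C) to the Weinreb amide should give (4S,5R)-5-hydroxy-4-methylhex-1-yn-3-one F4.
   - 6-endo-dig oxa-cyclization of the β-hydroxy ynone (AgOTf, 10 mol %, CH2Cl2, 23 °C) should give (2R,3S)-2,3-dimethyl-2,3-dihydro-4H-pyran-4-one F5.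
   - Electrophilic sulfenylation of the enol ether carbon with 4-MeC6H4SCl (CH2Cl2, −78 °C, then Et3N) should give (2R,3S)-2,3-dimethyl-5-(p-tolylsulfanyl)-2,3-dihydro-4H-pyran-4-one F6.
   - Oxidation with mCPBA (1.0 equiv, CH2Cl2, −78 °C) returns sulfoxide 10.

**Further compounds**
F1 | step 11 | dimethyl (5S)-4-[(5S,6R)-5,6-dimethyl-4-oxo-3-(p-tolylsulfinyl)oxan-2-yl]-2-(3-methylbut-2-en-1-yl)-3-oxo-5-propylheptanedioate | CCC[C@@H](CC(=O)OC)C(C1O[C@H](C)[C@H](C)C(=O)C1S(=O)c1ccc(C)cc1)C(=O)C(CC=C(C)C)C(=O)OC
F2 | step 11 | dimethyl (5S)-4-[(2R,3S)-2,3-dimethyl-4-oxo-3,4-dihydro-2H-pyran-6-yl]-2-(3-methylbut-2-en-1-yl)-3-oxo-5-propylheptanedioate | CCC[C@@H](CC(=O)OC)C(C1=CC(=O)[C@@H](C)[C@@H](C)O1)C(=O)C(CC=C(C)C)C(=O)OC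
F3 | step 10 | methyl (3S,4Z)-7-methoxy-6-(3-methylbut-2-en-1-yl)-3-propyl-5,7-bis(trimethylsilyloxy)hepta-4,6-dienoate | CCC[C@@H](CC(=O)OC)/C=C(O[Si](C)(C)C)/C(CC=C(C)C)=C(OC)O[Si](C)(C)C
F4 | step 4 | (4S,5R)-5-hydroxy-4-methylhex-1-yn-3-one | C[C@@H](O)[C@H](C)C(=O)C#C
F5 | step 4 | (2R,3S)-2,3-dimethyl-2,3-dihydro-4H-pyran-4-one | C1=CO[C@H](C)[C@H](C)C1=O
F6 | step 4 | (2R,3S)-2,3-dimethyl-5-(p-tolylsulfanyl)-2,3-dihydro-4H-pyran-4-one | Cc1ccc(cc1)SC1=CO[C@H](C)[C@H](C)C1=O
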